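The numbers in the tables were computed for substances that don't exist.

If a substrate meets a partner charged in excess and nothing else happens, the logarithm of the substrate falls evenly with time (pseudo-first-order), and this pace is the rate constant times the partner present. I read the flask asked about, followed so far as the epsilon run, on that footing.

| flask | substrate | partner | capture agent | temperature | remark | time |
|---|---|---|---|---|---|---|
| epsilon | 0.032 M | 4 equiv | 0.032 M | 0 °C | the very flask that is asked about, followed so far |  |
| eta | 0.032 M | 6 equiv | 0.032 M | −15 °C | run made earlier |  |
| flask | 0.032 M | 4.00 equiv | 0.0320 M | 0 °C |  | 5.0 min |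

- epsilon (time / min: target / %, substrate / %): 0.417: 22.3, 72.2; 1.00: 39.7, 54.7; 2.00: 54.1, 37.2; 5.00: 68.2, 25.2
- eta (time / min: target / %, substrate / %): 0.500: 3.3, 84.6; 1.33: 19.4, 64.2; 3.00: 41.0, 45.3; 8.00: 64.2, 21.7

(readings scatter by 1 percentage point)

- dawn: at 5.0 min add partner, 50.0% of the amount charged, then wait 2.5 min
- winter: at 5.0 min take out 90% of the by-product then present, then wait 2.5 min
- midnight: at 5.0 min raise the temperature by 25 K, then wait 2.5 min
- noon: change nothing and wait 2.5 min more

- target, in percent of the substrate first charged, at 5.0 min
- which option adds most target ("none" when 2 percentage points or less is all one gets) (dawn / winter / midnight / noon / none)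
- target present, in percent of the substrate first charged, after winter
- target present, in percent of the substrate first charged, after midnight

- the volume of additions can be left aside

1. The epsilon substrate falls at a pace of 0.781 min⁻¹ up to the first reading, but at 0.130 min⁻¹ between the last two readings. I take the ratio, 16.6%, as the share of partner still working at 3.50 min, the middle of that stretch, and I count any way back as lost partner.

2. Substrate consumption by itself, at one partner for each substrate lost, would leave 81.3% of the partner even at the last reading, more than that share. So I suppose that partner also goes another way. I assume it meets itself.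

3. The share is then one over one plus time divided by a life. Time multiplied by share, over one minus share, gives 0.698 min. This is my reading of the partner life, the time in which partner at its charged amount falls to half by meeting itself. On that assumption it varies inversely with the charge of partner.

4. At 5.0 min I reckon 12.2% of the partner left. Dawn raises the share to 62.2%. Summing the pace over 2.5 min, and reading all substrate lost as target, I get a gain of 12 percentage points. I commit to dawn, and for the target now to the reading, 68.2%. This reckoning gives no figure for winter or midnight.

5. The forecast gives 68% now, winter as best, 80% after winter and 69% after midnight. It reads the stall as “reversibility or by-product inhibition rather than lack of partner”, and it gives added partner about 7 points, so we differ on the best option.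

6. The flask gives 66.6% now. The best option is dawn, which adds 12 points, while winter adds 0.79 points. Target stands at 67.3% after winter and 5.18% after midnight.

    substrate + partner ⇌ open intermediate (K = 3.10 M⁻¹, k = 0.150 M⁻¹ s⁻¹, Ea = 57.0 kJ mol⁻¹, ΔH = −71.0 kJ mol⁻¹)
    open intermediate ⇌ target + by-product (K = 0.0730 M, k = 0.170 s⁻¹, Ea = 80.0 kJ mol⁻¹, ΔH = −28.0 kJ mol⁻¹)
    2 partner → self-condensation product (k = 0.0420 M⁻¹ s⁻¹, Ea = 60.0 kJ mol⁻¹)
    open intermediate + capture agent → trapped intermediate (k = 0.560 M⁻¹ s⁻¹, Ea = 53.0 kJ mol⁻¹)
    partner + by-product ⇌ idle adduct, settled at all times (K = 1300 M⁻¹, ΔH = −66.0 kJ mol⁻¹)
    (constants at 0 °C)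

The flask holds 16% of its partner free at 5.0 min, against my 12.2%, and a further 0.0205 M stands there as idle adduct. The neighbouring flask has 0.019 M of substrate, with the equivalents of partner held, so my partner life for it becomes 1.17 min. From that I reckon 19.0% of its partner left at 5.0 min. The neighbouring flask holds 23.3% of its partner free then, and its target stands at 60.7%.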